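**Plan**
- Retrosynthetic cuts, in order: the C3–O–Si and C2–O–benzoyl bonds; the C6–O bond of the oxirane (back to C1–OH and an activated C6–OH); the C3–H bond (back to a C3 enone); the C3–O and C6–O bonds together (back to a cyclohexa-1,3-diene and O2); finally C1–O and C2–O (back to benzoic acid).
- Enabling feature: in the six-membered carbocycle the C3–O and C6–O bonds lie 1,4 across the C4=C5 alkene, the imprint of O2 adding to a 1,3-diene. C1–O and C2–O form a cis diol on the former ipso and ortho carbons of benzoic acid.
- Forward order: benzoic acid supplies all seven carbons. The dioxolane (acetonide) ring forms first, then the 1,2-dioxine bridge by [4+2], which is opened by Kornblum–DeLaMare rearrangement. The oxirane closes by Mitsunobu cyclodehydration, and the C2 benzoate and free C3–OH are set last.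
- Stereochemistry: C1 and C2 come from the dioxygenase. O2 adds anti to the acetonide (C3–O and C6–O both β). C3 is turned to α by hydride delivery anti to the acetonide. C6 is inverted when C1–O closes the epoxide.

Key step: step 5

Convention: C1 is the quaternary ring carbon carrying C7 (CH2O), C2 is CH–OBz, C3 is CH–OH, C4=C5 is the alkene, C6 is the epoxide CH. β is the ring face of C7; α is the face of the C1–O and C2–O bonds. In these locants the target is (1S,2R,3R,6S), with all three ring oxygens α.

Assumption: the benzoate-oxidising mutant Ralstonia eutropha B9 is taken to be in hand as a laboratory culture, so benzoic acid is the purchased starting material.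

**Route**

Step 1
Reactants: 1 benzoic acid
Product: 2 (1S,2R)-1,2-dihydroxycyclohexa-3,5-diene-1-carboxylic acid
Conditions: Ralstonia eutropha B9 whole cells (benzoate 1,2-dioxygenase active, diol dehydrogenase blocked), sodium benzoate feed, fructose, mineral salts medium, air, 30 °C, pH 7; then pH 3, EtOAc extraction
Reagents that add atoms: dioxygen, O=O
Why: Enzymatic arene cis-dihydroxylation adds both atoms of O2 to the ipso and ortho carbons from one face, so C1 (S) and C2 (R) are set by the enzyme, and the blocked dehydrogenase prevents rearomatisation to catechol.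

Step 2
Reactants: 2 (1S,2R)-1,2-dihydroxycyclohexa-3,5-diene-1-carboxylic acid; 3 2,2-dimethoxypropane
Product: 4 1α,2α-O-isopropylidene derivative of 2 (acetonide acid, C1 and C2 unchanged)
Conditions: 2,2-dimethoxypropane, TsOH·H2O (cat.), acetone, 0 °C → rt
Reagents that add atoms: 2,2-dimethoxypropane (3), COC(C)(C)OC
Why: Acid-catalysed transketalisation closes the five-membered dioxolane readily on the cis diol, and catalytic acid at low temperature should limit dehydrative aromatisation of the dienediol.

Step 3
Reactants: 4 acetonide acid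
Product: 5 [1α,2α-(isopropylidenedioxy)cyclohexa-3,5-dien-1-yl]methanol (C7 primary alcohol)
Conditions: LiAlH4, THF, 0 °C → rt; Rochelle salt work-up
Reagents that add atoms: none
Why: LiAlH4 reduction of a carboxylic acid proceeds through the aluminium carboxylate to the primary alcohol, while the ketal, the unconjugated diene and the quaternary C1 are inert to hydride.

Step 4
Reactants: 5 C7 primary alcohol; 6 benzoyl chloride
Product: 7 [1α,2α-(isopropylidenedioxy)cyclohexa-3,5-dien-1-yl]methyl benzoate (diene benzoate)
Conditions: BzCl, Et3N, DMAP (cat.), CH2Cl2, 0 °C; used promptly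
Reagents that add atoms: benzoyl chloride (6), O=C(Cl)c1ccccc1
Why: DMAP-catalysed O-acylation of the only hydroxyl group installs the C7 benzoate of the target under conditions that leave the diene and ketal alone.

Step 5
Reactants: 7 diene benzoate
Product: 8 3β,6β-epidioxide of 7 (7,8-isopropylidenedioxy-2,3-dioxabicyclo[2.2.2]oct-5-ene; peroxide bridge anti to the acetonide, C4=C5 alkene)
Conditions: O2 (bubbled), 5,10,15,20-tetraphenylporphyrin (free base, cat.), CH2Cl2, white LED light, −20 °C
Reagents that add atoms: dioxygen, O=O
Why: Triplet-excited tetraphenylporphyrin transfers energy to O2, and the singlet oxygen adds to the s-cis-locked C3=C4–C5=C6 diene in a concerted suprafacial [4+2] cycloaddition, forming C3–O and C6–O and leaving the alkene at C4=C5. The closest known reaction type is the singlet-oxygen endoperoxidation of acetonide-protected arene cis-dihydrodiols. The one new ring, the six-membered 1,2-dioxine bridging C3 and C6, closes by cycloaddition with both C–O bonds formed on the same face, giving the 2,3-dioxabicyclo[2.2.2]oct-5-ene. C3 and C6 are set together under substrate control: the cis-fused dioxolane and its inward-pointing methyl group block the α face, so O2 should enter on the β face, anti to C1–O and C2–O. The step needs this facial selectivity and [4+2] chemoselectivity over ene reaction or diene dimerisation; the acetonide secures the first, and the planar cyclic diene, which has no allylic C–H aligned for an ene reaction and is kept cold and dilute, secures the second. The benzoate and the ketal do not react with singlet oxygen.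

Step 6
Reactants: 8 endoperoxide
Product: 9 6β-hydroxy-1α,2α-(isopropylidenedioxy)-3-oxocyclohex-4-en-1-yl]methyl benzoate (γ-hydroxy enone)
Conditions: Et3N, CH2Cl2, 0 °C → rt
Reagents that add atoms: none
Why: In this Kornblum–DeLaMare rearrangement the amine should remove the bridgehead hydrogen at C3, flanked only by C2–H, rather than C6–H beside the quaternary C1, and E2-type O–O cleavage then gives the C3 ketone while the C6–O bond keeps its β configuration.

Step 7
Reactants: 9 γ-hydroxy enone
Product: 10 3α,6β-diol ([3α,6β-dihydroxy-1α,2α-(isopropylidenedioxy)cyclohex-4-en-1-yl]methyl benzoate)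
Conditions: NaBH4, CeCl3·7H2O, MeOH, −78 °C
Reagents that add atoms: none
Why: In this Luche 1,2-reduction the cerium-activated carbonyl should take hydride on the β face, opposite the dioxolane on the neighbouring C2, which sets C3–OH α (cis to C2–O) without conjugate reduction or ester cleavage.

Step 8
Reactants: 10 3α,6β-diol
Product: 11 3α-O-tert-butyldiphenylsilyl ether of 10 (C6β–OH free)
Conditions: TBDPSCl, imidazole, DMF, 0 °C → rt
Reagents that add atoms: tert-butyldiphenylsilyl chloride, CC(C)(C)[Si](Cl)(c1ccccc1)c1ccccc1
Why: In this sterically controlled monosilylation the bulky chlorosilane should react at the C3 hydroxyl, which sits next to a CH carbon and cis to a vicinal ketal oxygen, and not at the neopentyl-type C6 hydroxyl beside quaternary C1 and cis to C7.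

Step 9
Reactants: 11 3α-silyl ether
Product: 12 1α,2α,6β-triol ([3α-(tert-butyldiphenylsilyloxy)-1α,2α,6β-trihydroxycyclohex-4-en-1-yl]methyl benzoate)
Conditions: TFA, H2O, CH2Cl2, 0 °C → rt
Reagents that add atoms: none
Why: Acid-catalysed ketal hydrolysis frees the C1/C2 diol, and the acid-robust TBDPS ether and both ester linkages should tolerate aqueous TFA at this temperature.

Step 10
Reactants: 12 1α,2α,6β-triol
Product: 13 1α,6α-epoxide ([3α-(tert-butyldiphenylsilyloxy)-1α,6α-epoxy-2α-hydroxycyclohex-4-en-1-yl]methyl benzoate)
Conditions: PPh3, DIAD, THF, 0 °C → rt (warm to 50 °C if slow)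
Reagents that add atoms: none
Why: In this Mitsunobu cyclodehydration of a trans-1,2-diol the allylic C6 hydroxyl becomes an oxyphosphonium leaving group and the tertiary C1 oxygen displaces it from the α face with inversion at C6, whereas the cis C1/C2 diol cannot close an epoxide and only forms a reversible phosphorane.

Step 11
Reactants: 13 epoxy alcohol; 6 benzoyl chloride
Product: 14 2α-O-benzoate of 13 (3α-silyl ether of the target)
Conditions: BzCl, pyridine, DMAP (cat.), CH2Cl2, 0 °C → rt
Reagents that add atoms: benzoyl chloride (6), O=C(Cl)c1ccccc1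
Why: DMAP-catalysed acylation of the single remaining hydroxyl group puts the benzoate on C2 without ambiguity, and the buffered basic medium leaves the vinyl epoxide closed.

Step 12
Reactants: 14 silyl-protected bis-benzoate
Product: 15 target, [(1S,2R,3R,6S)-2-(benzoyloxy)-1,6-epoxy-3-hydroxycyclohex-4-en-1-yl]methyl benzoate (route locants)
Conditions: Bu4NF, AcOH (1:1), THF, 0 °C → rt
Reagents that add atoms: none
Why: Fluoride-induced Si–O cleavage is driven by the strong Si–F bond, and the acetic acid buffer keeps the liberated C3 oxygen protonated so that the neighbouring C2 benzoate should not migrate and the epoxide should not open.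

**Compound list**
1 | benzoic acid | O=C(O)c1ccccc1 | starting material
2 | (1S,2R)-1,2-dihydroxycyclohexa-3,5-diene-1-carboxylic acid | OC(=O)[C@@]1(O)[C@H](O)C=CC=C1 | intermediate
3 | 2,2-dimethoxypropane | COC(C)(C)OC | starting material
4 | 1α,2α-O-isopropylidene acetonide acid | OC(=O)[C@@]12OC(C)(C)O[C@@H]1C=CC=C2 | intermediate
5 | [1α,2α-(isopropylidenedioxy)cyclohexa-3,5-dien-1-yl]methanol | OC[C@@]12OC(C)(C)O[C@@H]1C=CC=C2 | intermediate
6 | benzoyl chloride | O=C(Cl)c1ccccc1 | starting material
7 | diene benzoate (C7–OBz, C1/C2 acetonide) | O=C(OC[C@@]12OC(C)(C)O[C@@H]1C=CC=C2)c1ccccc1 | intermediate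
8 | 3β,6β-endoperoxide of 7 | O=C(OC[C@@]12OC(C)(C)O[C@@H]1[C@H]3OO[C@@H]2C=C3)c1ccccc1 | intermediate
9 | 3-oxo-6β-hydroxy enone acetonide | O=C(OC[C@@]12OC(C)(C)O[C@@H]1C(=O)C=C[C@H]2O)c1ccccc1 | intermediate
10 | 3α,6β-diol acetonide | O=C(OC[C@@]12OC(C)(C)O[C@@H]1[C@H](O)C=C[C@H]2O)c1ccccc1 | intermediate
11 | 3α-O-TBDPS, 6β-hydroxy acetonide | O=C(OC[C@@]12OC(C)(C)O[C@@H]1[C@H](O[Si](c3ccccc3)(c3ccccc3)C(C)(C)C)C=C[C@H]2O)c1ccccc1 | intermediate
12 | 3α-O-TBDPS 1α,2α,6β-triol | O=C(OC[C@@]1(O)[C@H](O)[C@H](O[Si](c2ccccc2)(c2ccccc2)C(C)(C)C)C=C[C@H]1O)c1ccccc1 | intermediate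
13 | 1α,6α-epoxy-2α-hydroxy-3α-O-TBDPS benzoate | O=C(OC[C@]12O[C@H]1C=C[C@@H](O[Si](c3ccccc3)(c3ccccc3)C(C)(C)C)[C@H]2O)c1ccccc1 | intermediate
14 | 1α,6α-epoxy-2α-benzoyloxy-3α-O-TBDPS benzoate | O=C(OC[C@]12O[C@H]1C=C[C@@H](O[Si](c3ccccc3)(c3ccccc3)C(C)(C)C)[C@H]2OC(=O)c4ccccc4)c1ccccc1 | intermediate
15 | [(1S,2R,3R,6S)-2-(benzoyloxy)-1,6-epoxy-3-hydroxycyclohex-4-en-1-yl]methyl benzoate | O=C(OC[C@]12O[C@H]1C=C[C@@H](O)[C@H]2OC(=O)c1ccccc1)c1ccccc1 | target

**Totals**
Total step count: 12. Longest linear sequence: 12 steps, from benzoic acid (fully linear).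

**Steps most likely to fail**

1. Step 6 (Kornblum–DeLaMare opening). The base may remove the C6 bridgehead hydrogen instead of the C3 one, giving the regioisomeric ketone, or the amine may trigger β-elimination and aromatisation of the enone once formed. Fallback, setting out from 8 and coming back at 9: the O–O bond is reduced with thiourea in MeOH at room temperature to the 3β,6β-diol acetonide F1. The less hindered C3 allylic alcohol of F1 is then oxidised selectively with TEMPO (cat.) and PhI(OAc)2 in CH2Cl2; the oxoammonium oxidant should discriminate against the neopentyl-type C6 carbinol. This gives hydroxy enone 9 without any base-mediated step.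

2. Step 10 (Mitsunobu epoxide closure). The phosphorus reagent may be tied up as the unreactive cis C1/C2 dioxaphosphorane, or the activated allylic C6 centre may undergo allylic transposition, elimination or capture by the hydrazide instead of ring closure. Fallback, setting out from 11 and coming back at 13: the single free hydroxyl of 11 is mesylated (MsCl, Et3N, CH2Cl2, −20 °C) to the C6β mesylate acetonide F5. Aqueous TFA then removes the ketal to give the C1/C2-diol C6β-mesylate F6. DBU in toluene closes the epoxide by intramolecular SN2 attack of C1–O on C6, giving 13 with the same inversion.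

3. Step 8 (site-selective silylation). Discrimination between the two secondary allylic hydroxyls may be poor, leading to silylation at C6, double silylation, or sluggish reaction at the C3 hydroxyl cis to the ketal. Fallback, setting out from 9 and coming back at 12: the only hydroxyl of enone 9 is capped first (TESOTf, 2,6-lutidine, CH2Cl2, −78 °C) to give the C6β triethylsilyl ether enone F2. Luche reduction as in step 7 gives the C3α alcohol F3. TBDPSCl with imidazole, now without a competing hydroxyl, gives the fully protected C3α-TBDPS, C6β-TES acetonide F4. Aqueous TFA removes the labile triethylsilyl ether and the ketal together, delivering triol 12.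

**Further compounds**
F1 | step 6 | 3β,6β-diol acetonide (C7 benzoate) | O=C(OC[C@@]12OC(C)(C)O[C@@H]1[C@@H](O)C=C[C@H]2O)c1ccccc1
F2 | step 8 | 6β-O-triethylsilyl 3-oxo enone acetonide | O=C(OC[C@@]12OC(C)(C)O[C@@H]1C(=O)C=C[C@H]2O[Si](CC)(CC)CC)c1ccccc1
F3 | step 8 | 3α-hydroxy 6β-O-triethylsilyl acetonide | O=C(OC[C@@]12OC(C)(C)O[C@@H]1[C@H](O)C=C[C@H]2O[Si](CC)(CC)CC)c1ccccc1
F4 | step 8 | 3α-O-TBDPS 6β-O-triethylsilyl acetonide | O=C(OC[C@@]12OC(C)(C)O[C@@H]1[C@H](O[Si](c3ccccc3)(c3ccccc3)C(C)(C)C)C=C[C@H]2O[Si](CC)(CC)CC)c1ccccc1
F5 | step 10 | 3α-O-TBDPS 6β-O-mesyl acetonide | O=C(OC[C@@]12OC(C)(C)O[C@@H]1[C@H](O[Si](c3ccccc3)(c3ccccc3)C(C)(C)C)C=C[C@H]2OS(C)(=O)=O)c1ccccc1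
F6 | step 10 | 3α-O-TBDPS 6β-O-mesyl 1α,2α-diol | O=C(OC[C@@]1(O)[C@H](O)[C@H](O[Si](c2ccccc2)(c2ccccc2)C(C)(C)C)C=C[C@H]1OS(C)(=O)=O)c1ccccc1
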